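**Retrosynthetic overview**

- The target is a 2,3-trans 3-methoxyflavanone, (2R,3R). The strategy rests on ring B: it has free OH groups at C2' and C5', para to each other, and C1' is bonded to C2. The quinone of this hydroquinone is a tautomer of the ortho-quinone methide at C2, which O1 of ring A can capture.
- Late disconnections: 5-OH from the 5-methyl ether peri to C4=O, the ring B OH groups from benzyl ethers, and C4=O from a C4 silyl ether.
- Key disconnection: the O1–C2 bond of ring C, back to alkylbenzoquinone 18 (redox-neutral isomerisation, then oxa-conjugate addition).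
- 18 is assembled by two C–C bonds. C4–C4a comes from a ring A aryllithium and a Weinreb amide, with C4 then set by chelation-controlled reduction. C1'–C2 comes from a ring B Grignard reagent opening methyl (R)-glycidate, which supplies C3.
- Rings A and B are bought (3,4,5-trimethoxyphenol, 2-methoxyhydroquinone). Ring C is the only ring formed, in step 13.

Key step: step 13

Remark on the chemistry: C4 is not a spectator in the ring closure, so it is set deliberately as the (4S) silyl ether (anti in the open chain, 3,4-cis in the chroman); its pseudo-axial preference next to the C5 methoxy group then reinforces the 2,3-trans outcome.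

**Route**

Step 1
Reactants: 1 2-methoxyhydroquinone
Product: 2 1,4-bis(benzyloxy)-2-methoxybenzene
Conditions: BnBr, K2CO3, DMF, 60 °C, N2
Reagents that add atoms: benzyl bromide, BrCc1ccccc1
Why: Williamson etherification of both phenoxides should give benzyl ethers that tolerate the organometallic steps and leave later by hydrogenolysis.

Step 2
Reactants: 2 1,4-bis(benzyloxy)-2-methoxybenzene
Product: 3 1,4-bis(benzyloxy)-2-bromo-5-methoxybenzene
Conditions: NBS, MeCN, 0 °C to rt, dark
Reagents that add atoms: N-bromosuccinimide, O=C1CCC(=O)N1Br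
Why: Electrophilic aromatic bromination should go to the one position that is para to the methoxy group and ortho to a benzyloxy group, the most activated and least hindered site of this 1,2,4-trialkoxybenzene.

Step 3
Reactants: 3 1,4-bis(benzyloxy)-2-bromo-5-methoxybenzene; 4 methyl (2R)-oxirane-2-carboxylate (methyl (R)-glycidate)
Product: 6 methyl (2R)-3-[2,5-bis(benzyloxy)-4-methoxyphenyl]-2-hydroxypropanoate, via arylmagnesium bromide 5 (not isolated)
Conditions: Mg, THF, 40 °C; then CuI (10 mol%), 4, THF, −40 to −20 °C; then H2O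
Reagents that add atoms: none
Why: Copper-catalysed SN2 opening of the epoxide by the aryl Grignard reagent at the unsubstituted carbon should form the C1'–C2 bond faster than attack on the ester at low temperature and does not touch the glycidate stereocentre, so C3 (R) is carried over from the chiral pool.

Step 4
Reactants: 6 methyl (2R)-3-[2,5-bis(benzyloxy)-4-methoxyphenyl]-2-hydroxypropanoate
Product: 7 methyl (2R)-3-[2,5-bis(benzyloxy)-4-methoxyphenyl]-2-methoxypropanoate
Conditions: MeI, Ag2O, MeCN, 40 °C, dark
Reagents that add atoms: iodomethane, CI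
Why: Purdie methylation alkylates the secondary hydroxyl without a strong base, so the stereocentre alpha to the ester should not be enolised.

Step 5
Reactants: 7 methyl (2R)-3-[2,5-bis(benzyloxy)-4-methoxyphenyl]-2-methoxypropanoate
Product: 8 (2R)-3-[2,5-bis(benzyloxy)-4-methoxyphenyl]-N,2-dimethoxy-N-methylpropanamide
Conditions: MeNHOMe·HCl, iPrMgCl, THF, −20 to 0 °C; then H2O
Reagents that add atoms: N,O-dimethylhydroxylamine hydrochloride, CNOC.Cl
Why: Aminolysis of the ester by the chloromagnesium amide of N,O-dimethylhydroxylamine (Weinreb amide formation) is fast at low temperature for alpha-alkoxy esters and should leave C3 unchanged.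

Step 6
Reactants: 9 3,4,5-trimethoxyphenol
Product: 10 2-bromo-3,4,5-trimethoxyphenol
Conditions: NBS (1.0 equiv), CH2Cl2, −78 to 0 °C
Reagents that add atoms: N-bromosuccinimide, O=C1CCC(=O)N1Br
Why: Electrophilic bromination ortho to the phenol should give a single monobromide because the only two free ring positions are equivalent by symmetry.

Step 7
Reactants: 10 2-bromo-3,4,5-trimethoxyphenol
Product: 11 1-(benzyloxy)-2-bromo-3,4,5-trimethoxybenzene
Conditions: BnBr, K2CO3, DMF, rt
Reagents that add atoms: benzyl bromide, BrCc1ccccc1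
Why: Williamson etherification masks the future O1 phenol as a benzyl ether, so that it can be freed together with the ring B benzyl ethers in step 11.

Step 8
Reactants: 11 1-(benzyloxy)-2-bromo-3,4,5-trimethoxybenzene; 8 (2R)-3-[2,5-bis(benzyloxy)-4-methoxyphenyl]-N,2-dimethoxy-N-methylpropanamide
Product: 14 (2R)-1-[2-(benzyloxy)-4,5,6-trimethoxyphenyl]-3-[2,5-bis(benzyloxy)-4-methoxyphenyl]-2-methoxypropan-1-one, via aryllithium 12 (not isolated), via lithium hemiaminal adduct 13 (not isolated)
Conditions: n-BuLi, THF, −78 °C; then 8, −78 to −40 °C; then H2O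
Reagents that add atoms: none
Why: Bromine–lithium exchange followed by Weinreb ketone synthesis should form the C4–C4a bond, because the chelated tetrahedral adduct 13 resists a second addition and collapses to the ketone only on quench, with C3 untouched at low temperature.

Step 9
Reactants: 14 (2R)-1-[2-(benzyloxy)-4,5,6-trimethoxyphenyl]-3-[2,5-bis(benzyloxy)-4-methoxyphenyl]-2-methoxypropan-1-one
Product: 15 (1S,2R)-1-[2-(benzyloxy)-4,5,6-trimethoxyphenyl]-3-[2,5-bis(benzyloxy)-4-methoxyphenyl]-2-methoxypropan-1-ol
Conditions: Zn(BH4)2, Et2O, −20 to 0 °C; then H2O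
Reagents that add atoms: none
Why: In this chelation-controlled (Cram chelate) reduction zinc bridges the carbonyl oxygen and the alpha-methoxy oxygen, and hydride should add to the face opposite the arylmethyl substituent at C3, which sets C4 as (S), anti to the C3 methoxy group.

Step 10
Reactants: 15 (1S,2R)-1-[2-(benzyloxy)-4,5,6-trimethoxyphenyl]-3-[2,5-bis(benzyloxy)-4-methoxyphenyl]-2-methoxypropan-1-ol
Product: 16 tert-butyl{[(1S,2R)-1-[2-(benzyloxy)-4,5,6-trimethoxyphenyl]-3-[2,5-bis(benzyloxy)-4-methoxyphenyl]-2-methoxypropyl]oxy}dimethylsilane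
Conditions: TBSOTf, 2,6-lutidine, CH2Cl2, −78 to 0 °C
Reagents that add atoms: tert-butyldimethylsilyl trifluoromethanesulfonate, CC(C)(C)[Si](C)(C)OS(=O)(=O)C(F)(F)F
Why: Silylation with the silyl triflate and a hindered base should cap the crowded benzylic alcohol without ionising it, and the silyl ether keeps C4 sp3 and C3 non-enolisable through the key step.

Step 11
Reactants: 16 tert-butyl{[(1S,2R)-1-[2-(benzyloxy)-4,5,6-trimethoxyphenyl]-3-[2,5-bis(benzyloxy)-4-methoxyphenyl]-2-methoxypropyl]oxy}dimethylsilane
Product: 17 2-[(2R,3S)-3-[(tert-butyldimethylsilyl)oxy]-3-(2-hydroxy-4,5,6-trimethoxyphenyl)-2-methoxypropyl]-5-methoxybenzene-1,4-diol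
Conditions: H2 (1 atm), 10% Pd/C, EtOAc, rt
Reagents that add atoms: none
Why: Hydrogenolysis of the three aryl benzyl ethers in neutral ethyl acetate should be much faster than cleavage of the hindered benzylic C4–O silyl ether, and it frees the ring B hydroquinone and the ring A phenol together.

Step 12
Reactants: 17 2-[(2R,3S)-3-[(tert-butyldimethylsilyl)oxy]-3-(2-hydroxy-4,5,6-trimethoxyphenyl)-2-methoxypropyl]-5-methoxybenzene-1,4-diol
Product: 18 2-[(2R,3S)-3-[(tert-butyldimethylsilyl)oxy]-3-(2-hydroxy-4,5,6-trimethoxyphenyl)-2-methoxypropyl]-5-methoxycyclohexa-2,5-diene-1,4-dione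
Conditions: Ag2O, Na2SO4, Et2O, rt, dark, 20 min; filter through Celite
Reagents that add atoms: none
Why: Ag2O is a mild two-electron oxidant that should convert the hydroquinone into the para-benzoquinone within minutes, while the lone ring A phenol and the silyl ether are left alone under these neutral heterogeneous conditions.

Step 13
Reactants: 18 2-[(2R,3S)-3-[(tert-butyldimethylsilyl)oxy]-3-(2-hydroxy-4,5,6-trimethoxyphenyl)-2-methoxypropyl]-5-methoxycyclohexa-2,5-diene-1,4-dione
Product: 20 (2R,3R,4S)-4-[(tert-butyldimethylsilyl)oxy]-2-(2,5-dihydroxy-4-methoxyphenyl)-3,5,6,7-tetramethoxychroman, via ortho-quinone methide 19 (not isolated)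
Conditions: Et3N (0.3 equiv), CH2Cl2 (degassed, 0.01 M), rt, Ar, dark
Reagents that add atoms: none
Why: Et3N removes a C2 hydrogen of alkylquinone 18, which is vinylogous to the C5' carbonyl, and O-protonation of the dienolate gives the 5'-hydroxy ortho-quinone methide 19, a tautomer at the same oxidation level, so neither oxidant nor reductant is needed. The ring A phenol, held ortho to C4a, adds through O1 to the methide carbon C2 in a 6-exo-trig oxa-conjugate addition that closes ring C and re-aromatises ring B as the free hydroquinone; the closest known reaction type is the base-induced tautomerisation of 2-alkyl-1,4-benzoquinones to ortho-quinone methides with intramolecular phenol capture to chromans. The new stereocentre C2 is controlled by C3 and C4: in the half-chair transition state the C4 silyloxy group sits pseudo-axial to avoid the peri C5 methoxy group, which places the cis-related C3 methoxy group equatorial, and the ring B methide carbon then takes the equatorial position, which should give the 2,3-trans (2R) isomer. Because phenoxide-triggered reopening to 19 is possible under the same conditions, the diequatorial trans isomer is also the thermodynamic sink. The step needs capture by O1 to outrun transfer of the C3 hydrogen to the methide oxygen, which would give an enol-ether styrene; the pre-placed phenol, the E geometry of the methide that keeps the C3 hydrogen away from the carbonyl oxygen, and the sp3 silyl ether at C4 that leaves C3 non-enolisable secure this. High dilution under argon limits hydrogen exchange between product hydroquinone 20 and unreacted quinone 18.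

Step 14
Reactants: 20 (2R,3R,4S)-4-[(tert-butyldimethylsilyl)oxy]-2-(2,5-dihydroxy-4-methoxyphenyl)-3,5,6,7-tetramethoxychroman
Product: 21 (2R,3R,4S)-2-[2,5-bis(benzyloxy)-4-methoxyphenyl]-4-[(tert-butyldimethylsilyl)oxy]-3,5,6,7-tetramethoxychroman
Conditions: BnBr, K2CO3, DMF (degassed), rt, Ar
Reagents that add atoms: benzyl bromide, BrCc1ccccc1
Why: Williamson benzylation of both hydroquinone oxygens protects ring B from the oxidant of step 16 and removes the free 2'-phenol, so that the O1–C2 bond can no longer reopen.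

Step 15
Reactants: 21 (2R,3R,4S)-2-[2,5-bis(benzyloxy)-4-methoxyphenyl]-4-[(tert-butyldimethylsilyl)oxy]-3,5,6,7-tetramethoxychroman
Product: 22 (2R,3S,4S)-2-[2,5-bis(benzyloxy)-4-methoxyphenyl]-3,5,6,7-tetramethoxychroman-4-ol
Conditions: Bu4NF, THF, rt to 45 °C; then H2O
Reagents that add atoms: none
Why: Fluoride-induced desilylation should free the C4 hydroxyl without acid, which the electron-rich benzylic C4–O bond would not tolerate (the C3 descriptor changes only through ligand priorities).

Step 16
Reactants: 22 (2R,3S,4S)-2-[2,5-bis(benzyloxy)-4-methoxyphenyl]-3,5,6,7-tetramethoxychroman-4-ol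
Product: 23 (2R,3R)-2-[2,5-bis(benzyloxy)-4-methoxyphenyl]-3,5,6,7-tetramethoxychroman-4-one
Conditions: Dess–Martin periodinane, CH2Cl2, rt
Reagents that add atoms: none
Why: Dess–Martin oxidation should convert the secondary benzylic alcohol into the C4 ketone without base, so C3 is not enolised and the beta-aryloxy O1–C2 bond is not opened to a chalcone.

Step 17
Reactants: 23 (2R,3R)-2-[2,5-bis(benzyloxy)-4-methoxyphenyl]-3,5,6,7-tetramethoxychroman-4-one
Product: 24 (2R,3R)-2-(2,5-dihydroxy-4-methoxyphenyl)-5-hydroxy-3,6,7-trimethoxychroman-4-one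
Conditions: BCl3, C6HMe5, CH2Cl2, −78 to 0 °C; then H2O
Reagents that add atoms: none
Why: BCl3 with pentamethylbenzene as benzyl-cation scavenger should cleave both aryl benzyl ethers at −78 °C, and on warming the boron chelate between the C4 carbonyl and O5 directs demethylation to the peri 5-methoxy group only (chelation-assisted selective ether cleavage).

**Compound list**

1 | 2-methoxyhydroquinone (2-methoxybenzene-1,4-diol) | COc1cc(O)ccc1O | starting material
2 | 1,4-bis(benzyloxy)-2-methoxybenzene | COc1cc(OCc2ccccc2)ccc1OCc1ccccc1 | intermediate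
3 | 1,4-bis(benzyloxy)-2-bromo-5-methoxybenzene | COc1cc(OCc2ccccc2)c(Br)cc1OCc1ccccc1 | intermediate
4 | methyl (2R)-oxirane-2-carboxylate (methyl (R)-glycidate) | COC(=O)[C@H]1CO1 | starting material
5 | [2,5-bis(benzyloxy)-4-methoxyphenyl]magnesium bromide | COc1cc(OCc2ccccc2)c([Mg]Br)cc1OCc1ccccc1 | intermediate (not isolated)
6 | methyl (2R)-3-[2,5-bis(benzyloxy)-4-methoxyphenyl]-2-hydroxypropanoate | COC(=O)[C@H](O)Cc1cc(OCc2ccccc2)c(OC)cc1OCc1ccccc1 | intermediate
7 | methyl (2R)-3-[2,5-bis(benzyloxy)-4-methoxyphenyl]-2-methoxypropanoate | COC(=O)[C@H](OC)Cc1cc(OCc2ccccc2)c(OC)cc1OCc1ccccc1 | intermediate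
8 | (2R)-3-[2,5-bis(benzyloxy)-4-methoxyphenyl]-N,2-dimethoxy-N-methylpropanamide | CON(C)C(=O)[C@H](OC)Cc1cc(OCc2ccccc2)c(OC)cc1OCc1ccccc1 | intermediate
9 | 3,4,5-trimethoxyphenol | COc1cc(O)cc(OC)c1OC | starting material
10 | 2-bromo-3,4,5-trimethoxyphenol | COc1cc(O)c(Br)c(OC)c1OC | intermediate
11 | 1-(benzyloxy)-2-bromo-3,4,5-trimethoxybenzene | COc1cc(OCc2ccccc2)c(Br)c(OC)c1OC | intermediate
12 | [2-(benzyloxy)-4,5,6-trimethoxyphenyl]lithium | COc1cc(OCc2ccccc2)c([Li])c(OC)c1OC | intermediate (not isolated)
13 | lithium (2R)-1-[2-(benzyloxy)-4,5,6-trimethoxyphenyl]-3-[2,5-bis(benzyloxy)-4-methoxyphenyl]-2-methoxy-1-[methoxy(methyl)amino]propan-1-olate (hemiaminal carbon not defined) | COc1cc(OCc2ccccc2)c(C(O[Li])(N(C)OC)[C@H](OC)Cc2cc(OCc3ccccc3)c(OC)cc2OCc2ccccc2)c(OC)c1OC | intermediate (not isolated)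
14 | (2R)-1-[2-(benzyloxy)-4,5,6-trimethoxyphenyl]-3-[2,5-bis(benzyloxy)-4-methoxyphenyl]-2-methoxypropan-1-one | COc1cc(OCc2ccccc2)c(C(=O)[C@H](OC)Cc2cc(OCc3ccccc3)c(OC)cc2OCc2ccccc2)c(OC)c1OC | intermediate
15 | (1S,2R)-1-[2-(benzyloxy)-4,5,6-trimethoxyphenyl]-3-[2,5-bis(benzyloxy)-4-methoxyphenyl]-2-methoxypropan-1-ol (anti) | COc1cc(OCc2ccccc2)c([C@H](O)[C@H](OC)Cc2cc(OCc3ccccc3)c(OC)cc2OCc2ccccc2)c(OC)c1OC | intermediate
16 | tert-butyl{[(1S,2R)-1-[2-(benzyloxy)-4,5,6-trimethoxyphenyl]-3-[2,5-bis(benzyloxy)-4-methoxyphenyl]-2-methoxypropyl]oxy}dimethylsilane | COc1cc(OCc2ccccc2)c([C@H](O[Si](C)(C)C(C)(C)C)[C@H](OC)Cc2cc(OCc3ccccc3)c(OC)cc2OCc2ccccc2)c(OC)c1OC | intermediate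
17 | 2-[(2R,3S)-3-[(tert-butyldimethylsilyl)oxy]-3-(2-hydroxy-4,5,6-trimethoxyphenyl)-2-methoxypropyl]-5-methoxybenzene-1,4-diol | COc1cc(O)c([C@H](O[Si](C)(C)C(C)(C)C)[C@H](OC)Cc2cc(O)c(OC)cc2O)c(OC)c1OC | intermediate
18 | 2-[(2R,3S)-3-[(tert-butyldimethylsilyl)oxy]-3-(2-hydroxy-4,5,6-trimethoxyphenyl)-2-methoxypropyl]-5-methoxycyclohexa-2,5-diene-1,4-dione | COC1=CC(=O)C(=CC1=O)C[C@@H](OC)[C@@H](O[Si](C)(C)C(C)(C)C)c1c(O)cc(OC)c(OC)c1OC | intermediate
19 | (6E)-6-[(2R,3S)-3-[(tert-butyldimethylsilyl)oxy]-3-(2-hydroxy-4,5,6-trimethoxyphenyl)-2-methoxypropylidene]-4-hydroxy-3-methoxycyclohexa-2,4-dien-1-one | COC1=CC(=O)/C(=C/[C@@H](OC)[C@@H](O[Si](C)(C)C(C)(C)C)c2c(O)cc(OC)c(OC)c2OC)C=C1O | intermediate (not isolated)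
20 | (2R,3R,4S)-4-[(tert-butyldimethylsilyl)oxy]-2-(2,5-dihydroxy-4-methoxyphenyl)-3,5,6,7-tetramethoxychroman (2,3-trans-3,4-cis) | COc1cc(O)c([C@H]2Oc3cc(OC)c(OC)c(OC)c3[C@H](O[Si](C)(C)C(C)(C)C)[C@@H]2OC)cc1O | intermediate
21 | (2R,3R,4S)-2-[2,5-bis(benzyloxy)-4-methoxyphenyl]-4-[(tert-butyldimethylsilyl)oxy]-3,5,6,7-tetramethoxychroman | COc1cc(OCc2ccccc2)c([C@H]2Oc3cc(OC)c(OC)c(OC)c3[C@H](O[Si](C)(C)C(C)(C)C)[C@@H]2OC)cc1OCc1ccccc1 | intermediate
22 | (2R,3S,4S)-2-[2,5-bis(benzyloxy)-4-methoxyphenyl]-3,5,6,7-tetramethoxychroman-4-ol | COc1cc(OCc2ccccc2)c([C@H]2Oc3cc(OC)c(OC)c(OC)c3[C@H](O)[C@@H]2OC)cc1OCc1ccccc1 | intermediate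
23 | (2R,3R)-2-[2,5-bis(benzyloxy)-4-methoxyphenyl]-3,5,6,7-tetramethoxychroman-4-one | COc1cc(OCc2ccccc2)c([C@H]2Oc3cc(OC)c(OC)c(OC)c3C(=O)[C@@H]2OC)cc1OCc1ccccc1 | intermediate
24 | (2R,3R)-2-(2,5-dihydroxy-4-methoxyphenyl)-5-hydroxy-3,6,7-trimethoxychroman-4-one | COc1cc(O)c([C@H]2Oc3cc(OC)c(OC)c(O)c3C(=O)[C@@H]2OC)cc1O | target

**Step count**

Total: 17 steps. Longest linear sequence: 15 steps (steps 1–5 and 8–17); the ring A branch is steps 6–7.

**Steps most likely to fail**

Step 13. The phenol may capture the methide from the wrong face, so that the 2,3-cis epimer builds up instead of 20. The fallback sets C2 under thermodynamic control in a separate operation. It sets out from quinone 18: the crude isomerisation product, containing (2S,3R,4S)-4-[(tert-butyldimethylsilyl)oxy]-2-(2,5-dihydroxy-4-methoxyphenyl)-3,5,6,7-tetramethoxychroman F1, is heated with DBU in degassed MeCN at 50 °C under argon. The 2'-phenoxide then reopens the O1–C2 bond by retro-oxa-conjugate addition, and re-closure should drain the material to the diequatorial 2,3-trans isomer, because the all-cis epimer must place either the C3 methoxy group axial with the C4 silyloxy group against the C5 methoxy group, or the aryl and silyloxy groups 1,3-diaxial. The fallback comes back to the route at 20.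

Step 17. Prolonged exposure to BCl3 may ionise the O1–C2 bond, which is benzylic to the electron-rich ring B, leading to ring opening or C2 epimerisation, or may strip a second methyl ether (6-OMe or 3-OMe). The fallback splits the deprotection into two milder reactions of different type and sets out from 23. MgI2·OEt2 in toluene at 60 °C should demethylate only the peri 5-methoxy group within its magnesium chelate, giving (2R,3R)-2-[2,5-bis(benzyloxy)-4-methoxyphenyl]-5-hydroxy-3,6,7-trimethoxychroman-4-one F2. Neutral hydrogenolysis (H2, 10% Pd/C, EtOAc, rt) then removes the two benzyl ethers, and the fallback comes back to the route at 24.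

Step 9. The ortho benzyloxy and methoxy groups of ring A may compete with the alpha-methoxy group for zinc, which would erode the anti selectivity at C4 and pass a C4 epimer mixture into the key step. The fallback sets C4 in a C–C bond-forming event instead of a hydride delivery and sets out from ester 7. DIBAL-H in CH2Cl2 at −78 °C should give (2R)-3-[2,5-bis(benzyloxy)-4-methoxyphenyl]-2-methoxypropanal F3, used at once. Aryllithium 12, made from 11 as in step 8, is added in THF at −78 °C; under non-chelating Felkin–Anh control this should favour the anti alcohol, which is purified by chromatography. The fallback comes back to the route at 15.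

**Further compounds**

F1 | step 13 | (2S,3R,4S)-4-[(tert-butyldimethylsilyl)oxy]-2-(2,5-dihydroxy-4-methoxyphenyl)-3,5,6,7-tetramethoxychroman | COc1cc(O)c([C@@H]2Oc3cc(OC)c(OC)c(OC)c3[C@H](O[Si](C)(C)C(C)(C)C)[C@@H]2OC)cc1O
F2 | step 17 | (2R,3R)-2-[2,5-bis(benzyloxy)-4-methoxyphenyl]-5-hydroxy-3,6,7-trimethoxychroman-4-one | COc1cc(OCc2ccccc2)c([C@H]2Oc3cc(OC)c(OC)c(O)c3C(=O)[C@@H]2OC)cc1OCc1ccccc1
F3 | step 9 | (2R)-3-[2,5-bis(benzyloxy)-4-methoxyphenyl]-2-methoxypropanal | O=C[C@H](OC)Cc1cc(OCc2ccccc2)c(OC)cc1OCc1ccccc1
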